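Remark on the chemistry: biogenetic numbering is used throughout (guaianolide half C1–C15, seco-eudesmanolide half C1'–C15'). The configuration is taken exactly as drawn (1R,2S,3S,7S,8R,10R,4'R,6'R,7'R,8'S,11'R), which is antipodal to the common 7α-H lactone series, so no isolated natural monomer is used and both halves are built de novo.

## Structural features

The target joins a guaian-12,8-olide (cyclopentene C1–C5 fused to cycloheptane C1/C5–C10, trans-fused α-methylene-γ-lactone on C7/C8) to a 1,10-seco-eudesman-12',8'-olide (cyclohexene C5'–C10' with a tetrasubstituted C5'=C10' bond, cis-fused lactone on C7'/C8', free C6' hydroxyl, C4' side chain ending in the C1' acetate). The bonds C1–C13' and C3–C11' make C1, C2, C3, C4, C5, C13' and C11' a bicyclo[2.2.1]heptene in which C2 (OAc) is the one-carbon bridge and C11' is a spiro quaternary carbon. Seven stereocenters are contiguous (C10–C1–C2–C3–C11'–C7'–C6'/C8'), and two of them (C1, C11') are quaternary. Read in three dimensions, the C2 acetate lies over the C4=C5 bond (away from the C13'–C11' bridge), the lactone carbonyl C12' is exo with C7' endo, and C3 is cis to C6' on the spirolactone, so the diene sits on the concave face of the cis-fused bicycle. Every facial choice of a cycloaddition is therefore the uphill one: anti to the C2 oxygen of a 5-oxycyclopentadiene, onto the hindered lactone face, and with quaternary C11' bonded to C3 against the electronic bias of the substituted diene. Fragile elements are the 5-acyloxycyclopentadiene (1,5-hydrogen shift), the α-methylene lactones, two acetates, the allylic C6' alcohol and the strained tetrasubstituted norbornene alkene. The key step exploits the fact that the only free hydroxyl, O6', ends up beneath C4 (about 3.5–4 Å from the C4 substituent by a hand model) and that C4 bears only a methyl (C15) that can be added last. C4 can therefore be a ketone whose enol oxygen is tied to O6' through a disiloxane, turning the union into a tethered intramolecular Diels–Alder reaction.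

## Logic of the disconnections

40 to 39: the C4–C15 bond is cut. Removing the methyl frees C4 to carry an oxygen function, and C15 returns last from a methyl-tin reagent. The forward step must couple a hindered tetrasubstituted norbornenyl triflate in the presence of lactones, acetates and a free alcohol.

39 to 37: the triflate O–S bond and the O6'–H bond are traced back to the two Si–O bonds of one disiloxane bridge between the C4 enol oxygen and O6'. The gain is that the protecting group of the only free hydroxyl and the activating group at C4 become one temporary ring. The forward step needs fluoride to unmask the C4 enolate (C3 is a bridgehead, so only the C4=C5 enolate can form) and trap it on oxygen.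

37 to 34 and 18 (key): C1–C13' and C3–C11' are cut together with the two Si–O bonds. This removes both quaternary centers, the bicycloheptene and the spiro junction in one operation and leaves two fragments of equal size. The forward step must form a cross-conjugated silyl dienol ether of 18 toward C3 without losing the C2 acetate, and the cycloaddition must outrun the 1,5-hydrogen shift and occur anti to the acetate.

18 to 14 to 13: the lactone C12–O8 bond is cut to an isopropenyl carbinol, then C7–C8 is cut by a retro carbonyl-ene reaction. Ring closure, C8–OH and the C7 isopropenyl group then arise in one step from an aldehyde and a prenyl group on a cyclopentenone. The forward ene step must set C7/C8 trans and in the right sense relative to the C10 methyl.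

13 to 11 to 7 to 5 to 4 to 1 and 2: the cyclopentenone is unravelled to a 2,5-disubstituted furan (Piancatelli retron), which gives the 2,3-disubstituted 4-hydroxycyclopentenone pattern in one step. The C2 configuration is corrected afterwards by an enzymatic hydrolysis and Mitsunobu pair that converges both epimers. The furan–C10 bond is cut to crotonaldehyde, so C10 comes from an organocatalytic Friedel–Crafts alkylation.

34 to 33 to 29: the C6'–O bond (allylic oxidation), the C11'=C13' methylene and the C1' oxygen (hydroboration of a terminal alkene) are removed. The forward allylic oxidation must choose C6' over C9', C14' and C4' and deliver oxygen on the convex face.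

29 to 27 to 25 to 24 to 20 and 22: the lactone C–O bond is cut to a γ-keto ester, C7'–C11' to an enolate alkylation, and the cyclohexadiene to an arene (Birch retron). The ortho-dialkyl arene fixes the tetrasubstituted C5'=C10' bond and the enol ether position without any regiochemical choice. The aryl–C4' bond is cut to an aryl Grignard reagent and a chiral secondary tosylate, so C4' comes from the chiral pool by inversion.

## Other disconnections considered

Alternative 1: the same two bonds (C1–C13', C3–C11') cut between the free diene A1 and 34, forward step an untethered biomimetic Diels–Alder reaction. This is the first plan that comes to mind. Nothing steers the three selectivities identified above: the concave lactone face, the face anti to the 5-acyloxy group, and C11' to C3. The bimolecular rate with a hindered 1,1-disubstituted dienophile must also compete with the 1,5-hydrogen shift of A1. The chosen plan makes the union intramolecular and fixes two of the three by geometry.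

Alternative 2: the same bonds, but with the diene as the cyclopentadienone dimethyl ketal A2, which cannot undergo a hydrogen shift and has no C2 stereocenter. Ketal hydrolysis of the adduct gives the 7-norbornenone A3, which is then reduced. Hydride reaches C2 from the open alkene side, and coordination to the exo lactone carbonyl also places oxygen toward the C13'–C11' bridge, so the C2 epimer of the target is expected. A bridging carbinol of this kind cannot be inverted by substitution, so the plan fails at C2.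

Alternative 3: C2–C3 is cut as well, giving the 2,3-seco dienal A4. The forward step is an acid-triggered iso-Nazarov 4π-electrocyclisation to a 2-hydroxycyclopentadiene that is trapped by 34. The precursor is very simple, but the hydroxydiene should tautomerise to a cyclopentenone under the acid it needs, the C2 configuration would rest on torquoselectivity alone, and the trapping stays bimolecular with the same unsolved facial problems.

Key step: step 22

## Route

Step 1
Reactants: 1 1-(furan-2-yl)but-3-en-1-ol; 2 (E)-but-2-enal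
Product: 4 (3R)-3-[5-(1-hydroxybut-3-en-1-yl)furan-2-yl]butan-1-ol, via furylbutanal 3 (not isolated)
Conditions: (2S,5S)-5-benzyl-2-tert-butyl-3-methylimidazolidin-4-one·CF3CO2H (20 mol %), THF/H2O, −30 °C; then NaBH4, EtOH, 0 °C
Reagents that add atoms: none
Why: Iminium-catalysed Friedel–Crafts alkylation of the 2-alkylfuran at C5; the benzyl group of the catalyst shields one face of the (E)-iminium ion and should set C10 as R, and in situ reduction avoids handling the aldehyde.

Step 2
Reactants: 4 (3R)-3-[5-(1-hydroxybut-3-en-1-yl)furan-2-yl]butan-1-ol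
Product: 5 1-{5-[(2R)-4-(tert-butyldiphenylsilyloxy)butan-2-yl]furan-2-yl}but-3-en-1-ol
Conditions: t-BuPh2SiCl, imidazole, CH2Cl2, 0 °C
Reagents that add atoms: tert-butyl(chloro)diphenylsilane, CC(C)(C)[Si](Cl)(c1ccccc1)c1ccccc1
Why: Selective silylation of the primary alcohol; the ether should survive the aqueous Lewis acid of the next step and keeps the chain oxygen from adding to the furan-derived cation.

Step 3
Reactants: 5 1-{5-[(2R)-4-(tert-butyldiphenylsilyloxy)butan-2-yl]furan-2-yl}but-3-en-1-ol
Product: 7 4-hydroxy-2-(prop-2-en-1-yl)-3-[(2R)-4-(tert-butyldiphenylsilyloxy)butan-2-yl]cyclopent-2-en-1-one (both C4 epimers), via trans-hydroxyenone 6 (not isolated)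
Conditions: Dy(OTf)3 (10 mol %), MeCN/H2O, 80 °C; then phosphate buffer pH 8, 60 °C
Reagents that add atoms: water, O
Why: Piancatelli rearrangement of a 5-alkyl-2-furylcarbinol (hydration, ring opening, 4π-electrocyclisation), then the known isomerisation of 4-hydroxy-4-alkyl-5-allylcyclopentenones to 2-allyl-3-alkyl-4-hydroxycyclopentenones; the carbinol configuration is erased and C2 forms as a mixture that step 6 corrects.

Step 4
Reactants: 7 4-hydroxy-2-(prop-2-en-1-yl)-3-[(2R)-4-(tert-butyldiphenylsilyloxy)butan-2-yl]cyclopent-2-en-1-one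
Product: 8 4-hydroxy-2-(3-methylbut-2-en-1-yl)-3-[(2R)-4-(tert-butyldiphenylsilyloxy)butan-2-yl]cyclopent-2-en-1-one (both C4 epimers)
Conditions: second-generation Grubbs catalyst RuCl2(=CHPh)(H2IMes)(PCy3) (5 mol %), 2-methylbut-2-ene, CH2Cl2, 40 °C
Reagents that add atoms: 2-methylbut-2-ene, CC=C(C)C
Why: Cross-metathesis of a terminal allyl group with 2-methylbut-2-ene is a standard way to a prenyl group; the tetrasubstituted enone is inert.

Step 5
Reactants: 8 4-hydroxy-2-(3-methylbut-2-en-1-yl)-3-[(2R)-4-(tert-butyldiphenylsilyloxy)butan-2-yl]cyclopent-2-en-1-one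
Product: 9 3-(3-methylbut-2-en-1-yl)-4-oxo-2-[(2R)-4-(tert-butyldiphenylsilyloxy)butan-2-yl]cyclopent-2-en-1-yl acetate (both C1 epimers)
Conditions: Ac2O, pyridine, DMAP (cat.), CH2Cl2, 0 °C
Reagents that add atoms: acetic anhydride, CC(=O)OC(C)=O
Why: Plain acylation of the secondary allylic alcohol; it sets up the enzymatic discrimination of the two carbinol configurations.

Step 6
Reactants: 9 3-(3-methylbut-2-en-1-yl)-4-oxo-2-[(2R)-4-(tert-butyldiphenylsilyloxy)butan-2-yl]cyclopent-2-en-1-yl acetate (both C1 epimers)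
Product: 11 (1S)-3-(3-methylbut-2-en-1-yl)-4-oxo-2-[(2R)-4-(tert-butyldiphenylsilyloxy)butan-2-yl]cyclopent-2-en-1-yl acetate, via 4R alcohol 10 (not isolated)
Conditions: Burkholderia cepacia lipase, phosphate buffer pH 7/acetone, 30 °C; then AcOH, PPh3, i-PrO2CN=NCO2i-Pr, THF, 0 °C
Reagents that add atoms: acetic acid, CC(O)=O
Why: Lipases hydrolyse the R acetate of 4-acyloxycyclopentenones and leave the S acetate; Mitsunobu esterification of the liberated R alcohol with acetic acid proceeds with inversion, so both epimers should converge on the 2S acetate (guaiane C2).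

Step 7
Reactants: 11 (1S)-3-(3-methylbut-2-en-1-yl)-4-oxo-2-[(2R)-4-(tert-butyldiphenylsilyloxy)butan-2-yl]cyclopent-2-en-1-yl acetate
Product: 12 (1S)-2-[(2R)-4-hydroxybutan-2-yl]-3-(3-methylbut-2-en-1-yl)-4-oxocyclopent-2-en-1-yl acetate
Conditions: HF·pyridine, THF/pyridine, 0 to 23 °C
Reagents that add atoms: none
Why: Buffered fluoride cleaves the silyl ether without touching the acetate or the enone.

Step 8
Reactants: 12 (1S)-2-[(2R)-4-hydroxybutan-2-yl]-3-(3-methylbut-2-en-1-yl)-4-oxocyclopent-2-en-1-yl acetate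
Product: 13 (1S)-3-(3-methylbut-2-en-1-yl)-4-oxo-2-[(2R)-4-oxobutan-2-yl]cyclopent-2-en-1-yl acetate
Conditions: Dess–Martin periodinane, NaHCO3, CH2Cl2, 0 °C
Reagents that add atoms: none
Why: Neutral Dess–Martin oxidation to the aldehyde; the stereocenter is β to the carbonyl and cannot epimerise.

Step 9
Reactants: 13 (1S)-3-(3-methylbut-2-en-1-yl)-4-oxo-2-[(2R)-4-oxobutan-2-yl]cyclopent-2-en-1-yl acetate
Product: 14 (2S,7S,8R,10R)-2-acetoxy-8-hydroxy-15-norguaia-1(5),11(13)-dien-4-one
Conditions: Me2AlCl, CH2Cl2, −78 to −20 °C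
Reagents that add atoms: none
Why: Type 1 intramolecular carbonyl-ene reaction (as in citronellal to isopulegol) closes the seven-membered ring between C8 and C7 through a chair-like array that places OH and isopropenyl trans; allylic strain with the cyclopentenone should hold the C10 methyl pseudo-axial, which relays C10 to C8 (OH anti to the methyl) and C7.

Step 10
Reactants: 14 (2S,7S,8R,10R)-2-acetoxy-8-hydroxy-15-norguaia-1(5),11(13)-dien-4-one
Product: 15 (2S,7S,8R,10R)-2-acetoxy-8,12-dihydroxy-15-norguaia-1(5),11(13)-dien-4-one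
Conditions: SeO2 (cat.), t-BuOOH, CH2Cl2, 23 °C
Reagents that add atoms: tert-butyl hydroperoxide, CC(C)(C)OO
Why: Selenium dioxide allylic oxidation (ene then 2,3-shift) of the methyl of an isopropenyl group is well precedented; the electron-poor enone alkene is much less reactive.

Step 11
Reactants: 15 (2S,7S,8R,10R)-2-acetoxy-8,12-dihydroxy-15-norguaia-1(5),11(13)-dien-4-one
Product: 18 (2S,7S,8R,10R)-2-acetoxy-4-oxo-15-norguaia-1(5),11(13)-dien-12,8-olide, via enal 16 (not isolated), via lactol 17 (not isolated)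
Conditions: MnO2, CH2Cl2, 23 °C
Reagents that add atoms: none
Why: MnO2 oxidises the allylic primary alcohol to the enal, which closes onto the C8 hydroxyl; the allylic lactol is oxidised further to the trans-fused α-methylene lactone, a standard sequence for 2-methylene-1,4-diols.

Step 12
Reactants: 19 4-bromo-3-methylphenol
Product: 20 (4-bromo-3-methylphenoxy)(tert-butyl)dimethylsilane
Conditions: t-BuMe2SiCl, imidazole, DMF, 23 °C
Reagents that add atoms: tert-butyl(chloro)dimethylsilane, CC(C)(C)[Si](C)(C)Cl
Why: Routine phenol silylation; the aryl silyl ether later becomes a regiodefined silyl enol ether in the Birch reduction.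

Step 13
Reactants: 21 (S)-pent-4-en-2-ol
Product: 22 (S)-pent-4-en-2-yl 4-methylbenzenesulfonate
Conditions: TsCl, pyridine, DMAP (cat.), CH2Cl2, 0 °C
Reagents that add atoms: 4-methylbenzenesulfonyl chloride, Cc1ccc(cc1)S(Cl)(=O)=O
Why: Sulfonylation at oxygen leaves the carbinol configuration untouched.

Step 14
Reactants: 20 (4-bromo-3-methylphenoxy)(tert-butyl)dimethylsilane; 22 (S)-pent-4-en-2-yl 4-methylbenzenesulfonate
Product: 24 tert-butyldimethyl{3-methyl-4-[(2R)-pent-4-en-2-yl]phenoxy}silane, via aryl Grignard reagent 23 (not isolated)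
Conditions: Mg, THF, 50 °C; then 22, CuI (10 mol %), TMEDA, LiOMe, THF, 0 °C
Reagents that add atoms: none
Why: Copper-catalysed coupling of aryl Grignard reagents with unactivated secondary tosylates is an SN2 process with inversion, so the S tosylate should give the R benzylic center that becomes C4'.

Step 15
Reactants: 24 tert-butyldimethyl{3-methyl-4-[(2R)-pent-4-en-2-yl]phenoxy}silane
Product: 25 tert-butyldimethyl({5-methyl-4-[(2R)-pent-4-en-2-yl]cyclohexa-1,4-dien-1-yl}oxy)silane
Conditions: Li, NH3 (l), THF, t-BuOH, −78 to −33 °C; NH4Cl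
Reagents that add atoms: none
Why: Birch reduction keeps the oxygen and both alkyl groups on sp2 carbons, so only the 1,4-diene with the tetrasubstituted C5'=C10' bond and the C8'=C7' silyl enol ether can form; the isolated terminal alkene is not reduced.

Step 16
Reactants: 25 tert-butyldimethyl({5-methyl-4-[(2R)-pent-4-en-2-yl]cyclohexa-1,4-dien-1-yl}oxy)silane
Product: 27 ethyl 2-{4-methyl-2-oxo-5-[(2R)-pent-4-en-2-yl]cyclohex-4-en-1-yl}acetate (both C1 epimers), via lithium enolate 26 (not isolated)
Conditions: MeLi, THF, 0 to 23 °C; then DMPU, ICH2CO2Et, −78 °C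
Reagents that add atoms: ethyl iodoacetate, CCOC(=O)CI
Why: Cleavage of the silyl enol ether gives the regiodefined C7' enolate, which is alkylated at low temperature before proton transfer to the more acidic C9' side can occur.

Step 17
Reactants: 27 ethyl 2-{4-methyl-2-oxo-5-[(2R)-pent-4-en-2-yl]cyclohex-4-en-1-yl}acetate
Product: 29 (3aS,7aS)-6-methyl-5-[(2R)-pent-4-en-2-yl]-3a,4,7,7a-tetrahydro-1-benzofuran-2(3H)-one, via cis hydroxy ester 28 (not isolated)
Conditions: ketoreductase (screened for the 7'S,8'S product), NADP+ (cat.), i-PrOH, phosphate buffer pH 8, 30 °C; then PPTS, PhMe, 60 °C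
Reagents that add atoms: none
Why: Enzymatic reduction with dynamic kinetic resolution: the C7' epimers interconvert through the enol while the enzyme reduces only one of them, setting C8' and C7' cis; the cis γ-hydroxy ester then lactonises.

Step 18
Reactants: 29 (3aS,7aS)-6-methyl-5-[(2R)-pent-4-en-2-yl]-3a,4,7,7a-tetrahydro-1-benzofuran-2(3H)-one
Product: 30 (3aS,7aS)-5-[(2R)-5-hydroxypentan-2-yl]-6-methyl-3a,4,7,7a-tetrahydro-1-benzofuran-2(3H)-one
Conditions: 9-BBN, THF, 0 to 23 °C; then H2O2, NaOAc (aq), 0 °C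
Reagents that add atoms: hydrogen peroxide, OO
Why: 9-BBN hydroborates the monosubstituted alkene anti-Markovnikov and leaves the tetrasubstituted alkene and the lactone alone; buffered oxidation protects the lactone.

Step 19
Reactants: 30 (3aS,7aS)-5-[(2R)-5-hydroxypentan-2-yl]-6-methyl-3a,4,7,7a-tetrahydro-1-benzofuran-2(3H)-one
Product: 32 (3aS,7aS)-5-[(2R)-5-hydroxypentan-2-yl]-6-methyl-3-methylidene-3a,4,7,7a-tetrahydro-1-benzofuran-2(3H)-one, via Mannich base 31 (not isolated)
Conditions: LDA (2.2 equiv), THF, −78 °C; Me2N=CH2 I; then MeI, MeOH; NaHCO3 (aq), CH2Cl2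
Reagents that add atoms: N,N-dimethylmethyleneiminium iodide, C=[N+](C)C.[I-]
Why: Standard α-methylenation of a γ-lactone (aminomethylation of the enolate, quaternisation, elimination); the extra equivalent of base holds the primary alcohol as its alkoxide.

Step 20
Reactants: 32 (3aS,7aS)-5-[(2R)-5-hydroxypentan-2-yl]-6-methyl-3-methylidene-3a,4,7,7a-tetrahydro-1-benzofuran-2(3H)-one
Product: 33 (4R)-4-[(3aS,7aS)-6-methyl-3-methylidene-2-oxo-2,3,3a,4,7,7a-hexahydro-1-benzofuran-5-yl]pentyl acetate
Conditions: Ac2O, pyridine, DMAP (cat.), CH2Cl2, 0 °C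
Reagents that add atoms: acetic anhydride, CC(=O)OC(C)=O
Why: Acetylation of the primary alcohol installs the C1' acetate before the second hydroxyl exists, so no differentiation of alcohols is needed.

Step 21
Reactants: 33 (4R)-4-[(3aS,7aS)-6-methyl-3-methylidene-2-oxo-2,3,3a,4,7,7a-hexahydro-1-benzofuran-5-yl]pentyl acetate
Product: 34 (4R)-4-[(3aR,4R,7aS)-4-hydroxy-6-methyl-3-methylidene-2-oxo-3a,4,7,7a-tetrahydro-1-benzofuran-5-yl]pentyl acetate
Conditions: SeO2 (cat.), t-BuOOH, CH2Cl2, 23 °C
Reagents that add atoms: tert-butyl hydroperoxide, CC(C)(C)OO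
Why: Allylic hydroxylation by ene reaction and 2,3-shift keeps the C5'=C10' bond in place; a ring CH2 is preferred over CH3 and CH, C9' is deactivated by the adjacent lactone oxygen, selenium should attack the less hindered C10' end, and oxygen should arrive on the convex face (cis to H7').

Step 22
Reactants: 34 (4R)-4-[(3aR,4R,7aS)-4-hydroxy-6-methyl-3-methylidene-2-oxo-3a,4,7,7a-tetrahydro-1-benzofuran-5-yl]pentyl acetate; 18 (2S,7S,8R,10R)-2-acetoxy-4-oxo-15-norguaia-1(5),11(13)-dien-12,8-olide
Product: 37 cycloadduct with the C4 enol oxygen joined to O6' by a 1,1,3,3-tetraisopropyldisiloxane-1,3-diyl bridge (15-nor skeleton of 40), via disiloxanyl triflate 35 (not isolated), via tethered trienol ether 36 (not isolated)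
Conditions: (i-Pr2SiCl)2O, AgOTf, CH2Cl2, 0 °C; 34, 2,6-lutidine, −78 to 0 °C; then 18, Et3N, −78 to 23 °C; then PhMe, 60 °C
Reagents that add atoms: 1,3-dichloro-1,1,3,3-tetraisopropyldisiloxane, CC(C)[Si](Cl)(C(C)C)O[Si](Cl)(C(C)C)C(C)C
Why: O6' is silylated by one end of the disiloxane bis(triflate), and the other end converts the C4 ketone of 18 by soft enolisation toward C3 (the only α' CH2) into a 2-siloxy-5-acetoxycyclopentadiene that carries the dienophile. A concerted, asynchronous [4+2] addition then forms C1–C13' and C3–C11'; the closest known reaction type is the silicon-tethered type 2 intramolecular Diels–Alder reaction, in which the tether leaves from an internal diene carbon and a bridgehead enol ether results. Two rings close: the six-membered carbocycle C1–C13'–C11'–C3–C4–C5 of the bicycloheptene by suprafacial cycloaddition, and the ten-membered ring C3–C4–O–Si–O–Si–O–C6'–C7'–C11' in the tethered mode. A single R2Si bridge (O···O about 2.7 Å) is judged too short for the estimated 3.5–4 Å O4···O6' separation, hence the disiloxane. C11' is set by the tether, which starts at O6' and so presents the lactone face syn to C6'. C7' should be endo because it carries the tether toward O4, and C12' exo, as is usual for α-methylene lactones. C1 and C3 are set by addition anti to the C2 acetate: the pseudo-axial C14 methyl lies on the acetate face and the exo lactone carbonyl would clash with the acetate there, which should outweigh the syn-directing effect of a 5-oxygen substituent. The step needs C11' to bond to C3 against the electronic bias of a 2-siloxydiene; the tether reach and the avoidance of vicinal quaternary centers C1/C11' are what secure it. The intramolecular rate also has to beat the 1,5-hydrogen shift from C2.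

Step 23
Reactants: 37 cycloadduct with the C4 enol oxygen joined to O6' by a 1,1,3,3-tetraisopropyldisiloxane-1,3-diyl bridge
Product: 39 C4 enol trifluoromethanesulfonate with free 6'-hydroxyl (15-nor-4-triflyloxy analogue of 40), via fluorosilyl ether 38 (not isolated)
Conditions: CsF, PhNTf2, DME, 23 °C; then HF·pyridine, THF, 0 °C
Reagents that add atoms: N-phenylbis(trifluoromethanesulfonimide), O=S(=O)(N(c1ccccc1)S(=O)(=O)C(F)(F)F)C(F)(F)F
Why: Fluoride cleaves the more labile enol Si–O bond; the enolate can only be C4=C5 because C3 is a bridgehead, and it is trapped on oxygen as the triflate; buffered HF then frees the 6'-hydroxyl.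

Step 24
Reactants: 39 C4 enol trifluoromethanesulfonate with free 6'-hydroxyl
Product: 40 target compound CNP0211028.4 (1R,2S,3S,7S,8R,10R,4'R,6'R,7'R,8'S,11'R)
Conditions: Me4Sn, Pd2(dba)3 (5 mol %), AsPh3, LiCl, NMP, 60 °C
Reagents that add atoms: tetramethylstannane, C[Sn](C)(C)C
Why: Stille coupling of an alkenyl triflate with tetramethyltin under neutral conditions installs C15; lactones, acetates, the α-methylene lactone and the free alcohol should be tolerated, and no stereocenter is touched.

## Compound list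

1 | 1-(furan-2-yl)but-3-en-1-ol (racemic) | C=CCC(O)c1ccco1 | starting material
2 | (E)-but-2-enal | C/C=C/C=O | starting material
3 | (3R)-3-[5-(1-hydroxybut-3-en-1-yl)furan-2-yl]butanal | C=CCC(O)c1ccc([C@H](C)CC=O)o1 | intermediate (not isolated)
4 | (3R)-3-[5-(1-hydroxybut-3-en-1-yl)furan-2-yl]butan-1-ol | C=CCC(O)c1ccc([C@H](C)CCO)o1 | intermediate
5 | 1-{5-[(2R)-4-(tert-butyldiphenylsilyloxy)butan-2-yl]furan-2-yl}but-3-en-1-ol | C=CCC(O)c1ccc([C@H](C)CCO[Si](c2ccccc2)(c2ccccc2)C(C)(C)C)o1 | intermediate
6 | 4-hydroxy-5-(prop-2-en-1-yl)-4-[(2R)-4-(tert-butyldiphenylsilyloxy)butan-2-yl]cyclopent-2-en-1-one (4,5-trans, both ring antipodes) | C=CCC1C(=O)C=CC1(O)[C@H](C)CCO[Si](c2ccccc2)(c2ccccc2)C(C)(C)C | intermediate (not isolated)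
7 | 4-hydroxy-2-(prop-2-en-1-yl)-3-[(2R)-4-(tert-butyldiphenylsilyloxy)butan-2-yl]cyclopent-2-en-1-one (both C4 epimers) | C=CCC1=C([C@H](C)CCO[Si](c2ccccc2)(c2ccccc2)C(C)(C)C)C(O)CC1=O | intermediate
8 | 4-hydroxy-2-(3-methylbut-2-en-1-yl)-3-[(2R)-4-(tert-butyldiphenylsilyloxy)butan-2-yl]cyclopent-2-en-1-one (both C4 epimers) | CC(C)=CCC1=C([C@H](C)CCO[Si](c2ccccc2)(c2ccccc2)C(C)(C)C)C(O)CC1=O | intermediate
9 | 3-(3-methylbut-2-en-1-yl)-4-oxo-2-[(2R)-4-(tert-butyldiphenylsilyloxy)butan-2-yl]cyclopent-2-en-1-yl acetate (both C1 epimers) | CC(C)=CCC1=C([C@H](C)CCO[Si](c2ccccc2)(c2ccccc2)C(C)(C)C)C(OC(C)=O)CC1=O | intermediate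
10 | (4R)-4-hydroxy-2-(3-methylbut-2-en-1-yl)-3-[(2R)-4-(tert-butyldiphenylsilyloxy)butan-2-yl]cyclopent-2-en-1-one | CC(C)=CCC1=C([C@H](C)CCO[Si](c2ccccc2)(c2ccccc2)C(C)(C)C)[C@H](O)CC1=O | intermediate (not isolated)
11 | (1S)-3-(3-methylbut-2-en-1-yl)-4-oxo-2-[(2R)-4-(tert-butyldiphenylsilyloxy)butan-2-yl]cyclopent-2-en-1-yl acetate | CC(C)=CCC1=C([C@H](C)CCO[Si](c2ccccc2)(c2ccccc2)C(C)(C)C)[C@@H](OC(C)=O)CC1=O | intermediate
12 | (1S)-2-[(2R)-4-hydroxybutan-2-yl]-3-(3-methylbut-2-en-1-yl)-4-oxocyclopent-2-en-1-yl acetate | CC(C)=CCC1=C([C@H](C)CCO)[C@@H](OC(C)=O)CC1=O | intermediate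
13 | (1S)-3-(3-methylbut-2-en-1-yl)-4-oxo-2-[(2R)-4-oxobutan-2-yl]cyclopent-2-en-1-yl acetate | CC(C)=CCC1=C([C@H](C)CC=O)[C@@H](OC(C)=O)CC1=O | intermediate
14 | (2S,7S,8R,10R)-2-acetoxy-8-hydroxy-15-norguaia-1(5),11(13)-dien-4-one | O[C@@H]1C[C@@H](C)C2=C(C[C@H]1C(C)=C)C(=O)C[C@@H]2OC(C)=O | intermediate
15 | (2S,7S,8R,10R)-2-acetoxy-8,12-dihydroxy-15-norguaia-1(5),11(13)-dien-4-one | O[C@@H]1C[C@@H](C)C2=C(C[C@H]1C(=C)CO)C(=O)C[C@@H]2OC(C)=O | intermediate
16 | (2S,7S,8R,10R)-2-acetoxy-8-hydroxy-4-oxo-15-norguaia-1(5),11(13)-dien-12-al | O[C@@H]1C[C@@H](C)C2=C(C[C@H]1C(=C)C=O)C(=O)C[C@@H]2OC(C)=O | intermediate (not isolated)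
17 | (2S,7S,8R,10R)-2-acetoxy-12-hydroxy-8,12-epoxy-15-norguaia-1(5),11(13)-dien-4-one (lactol, both anomers) | C=C1C(O)O[C@@H]2C[C@@H](C)C3=C(C[C@@H]12)C(=O)C[C@@H]3OC(C)=O | intermediate (not isolated)
18 | (2S,7S,8R,10R)-2-acetoxy-4-oxo-15-norguaia-1(5),11(13)-dien-12,8-olide | C=C1C(=O)O[C@@H]2C[C@@H](C)C3=C(C[C@@H]12)C(=O)C[C@@H]3OC(C)=O | intermediate
19 | 4-bromo-3-methylphenol | Cc1cc(O)ccc1Br | starting material
20 | (4-bromo-3-methylphenoxy)(tert-butyl)dimethylsilane | Cc1cc(O[Si](C)(C)C(C)(C)C)ccc1Br | intermediate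
21 | (S)-pent-4-en-2-ol | C[C@H](O)CC=C | starting material
22 | (S)-pent-4-en-2-yl 4-methylbenzenesulfonate | C[C@H](OS(=O)(=O)c1ccc(C)cc1)CC=C | intermediate
23 | [4-(tert-butyldimethylsilyloxy)-2-methylphenyl]magnesium bromide | Cc1cc(O[Si](C)(C)C(C)(C)C)ccc1[Mg]Br | intermediate (not isolated)
24 | tert-butyldimethyl{3-methyl-4-[(2R)-pent-4-en-2-yl]phenoxy}silane | C=CC[C@@H](C)c1ccc(O[Si](C)(C)C(C)(C)C)cc1C | intermediate
25 | tert-butyldimethyl({5-methyl-4-[(2R)-pent-4-en-2-yl]cyclohexa-1,4-dien-1-yl}oxy)silane | C=CC[C@@H](C)C1=C(C)CC(O[Si](C)(C)C(C)(C)C)=CC1 | intermediate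
26 | lithium 5-methyl-4-[(2R)-pent-4-en-2-yl]cyclohexa-1,4-dien-1-olate | C=CC[C@@H](C)C1=C(C)CC([O-])=CC1.[Li+] | intermediate (not isolated)
27 | ethyl 2-{4-methyl-2-oxo-5-[(2R)-pent-4-en-2-yl]cyclohex-4-en-1-yl}acetate (both C1 epimers) | C=CC[C@@H](C)C1=C(C)CC(=O)C(CC(=O)OCC)C1 | intermediate
28 | ethyl 2-{(1S,6S)-6-hydroxy-4-methyl-3-[(2R)-pent-4-en-2-yl]cyclohex-3-en-1-yl}acetate | O[C@H]1CC(C)=C([C@H](C)CC=C)C[C@H]1CC(=O)OCC | intermediate (not isolated)
29 | (3aS,7aS)-6-methyl-5-[(2R)-pent-4-en-2-yl]-3a,4,7,7a-tetrahydro-1-benzofuran-2(3H)-one | C1C(=O)O[C@H]2CC(C)=C([C@H](C)CC=C)C[C@@H]12 | intermediate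
30 | (3aS,7aS)-5-[(2R)-5-hydroxypentan-2-yl]-6-methyl-3a,4,7,7a-tetrahydro-1-benzofuran-2(3H)-one | C1C(=O)O[C@H]2CC(C)=C([C@H](C)CCCO)C[C@@H]12 | intermediate
31 | (3aS,7aS)-3-[(dimethylamino)methyl]-5-[(2R)-5-hydroxypentan-2-yl]-6-methyl-3a,4,7,7a-tetrahydro-1-benzofuran-2(3H)-one (C3 epimers) | CN(C)CC1C(=O)O[C@H]2CC(C)=C([C@H](C)CCCO)C[C@@H]12 | intermediate (not isolated)
32 | (3aS,7aS)-5-[(2R)-5-hydroxypentan-2-yl]-6-methyl-3-methylidene-3a,4,7,7a-tetrahydro-1-benzofuran-2(3H)-one | C=C1C(=O)O[C@H]2CC(C)=C([C@H](C)CCCO)C[C@@H]12 | intermediate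
33 | (4R)-4-[(3aS,7aS)-6-methyl-3-methylidene-2-oxo-2,3,3a,4,7,7a-hexahydro-1-benzofuran-5-yl]pentyl acetate | C=C1C(=O)O[C@H]2CC(C)=C([C@H](C)CCCOC(C)=O)C[C@@H]12 | intermediate
34 | (4R)-4-[(3aR,4R,7aS)-4-hydroxy-6-methyl-3-methylidene-2-oxo-3a,4,7,7a-tetrahydro-1-benzofuran-5-yl]pentyl acetate | C=C1C(=O)O[C@H]2CC(C)=C([C@H](C)CCCOC(C)=O)[C@H](O)[C@@H]12 | intermediate
35 | 6'-O-[1,1,3,3-tetraisopropyl-3-(trifluoromethanesulfonyloxy)disiloxan-1-yl] derivative of 34 | C=C1C(=O)O[C@H]2CC(C)=C([C@H](C)CCCOC(C)=O)[C@H](O[Si](C(C)C)(C(C)C)O[Si](OS(=O)(=O)C(F)(F)F)(C(C)C)C(C)C)[C@@H]12 | intermediate (not isolated)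
36 | 3,4-dienol ether of 18 linked through O4–Si(i-Pr)2–O–Si(i-Pr)2–O6' to 34 | C=C1C(=O)O[C@@H]2C[C@@H](C)C3=C(C[C@@H]12)C(O[Si](C(C)C)(C(C)C)O[Si](C(C)C)(C(C)C)O[C@H]4C(=C(C)C[C@@H]5OC(=O)C(=C)[C@H]45)[C@H](C)CCCOC(C)=O)=C[C@@H]3OC(C)=O | intermediate (not isolated)
37 | cycloadduct: 15-nor skeleton of 40 with C4–O and O6' bridged by 1,1,3,3-tetraisopropyldisiloxane-1,3-diyl (1R,2S,3S,7S,8R,10R,4'R,6'R,7'S,8'S,11'S) | C=C1C(=O)O[C@@H]2C[C@@H](C)[C@]34C[C@@]5(C(=O)O[C@H]6CC(C)=C([C@H](C)CCCOC(C)=O)[C@H](O[Si]7(C(C)C)C(C)C)[C@H]65)[C@H](C(O[Si](C(C)C)(C(C)C)O7)=C3C[C@@H]12)[C@@H]4OC(C)=O | intermediate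
38 | C4 enol trifluoromethanesulfonate bearing the 6'-O-(3-fluoro-1,1,3,3-tetraisopropyldisiloxan-1-yl) group | C=C1C(=O)O[C@@H]2C[C@@H](C)[C@]34C[C@@]5(C(=O)O[C@H]6CC(C)=C([C@H](C)CCCOC(C)=O)[C@H](O[Si](C(C)C)(C(C)C)O[Si](F)(C(C)C)C(C)C)[C@H]65)[C@H](C(OS(=O)(=O)C(F)(F)F)=C3C[C@@H]12)[C@@H]4OC(C)=O | intermediate (not isolated)
39 | C4 enol trifluoromethanesulfonate with free 6'-hydroxyl (15-nor-4-triflyloxy analogue of 40) | C=C1C(=O)O[C@@H]2C[C@@H](C)[C@]34C[C@@]5(C(=O)O[C@H]6CC(C)=C([C@H](C)CCCOC(C)=O)[C@H](O)[C@H]65)[C@H](C(OS(=O)(=O)C(F)(F)F)=C3C[C@@H]12)[C@@H]4OC(C)=O | intermediate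
40 | CNP0211028.4 (1R,2S,3S,7S,8R,10R,4'R,6'R,7'R,8'S,11'R) | C=C1C(=O)O[C@@H]2C[C@@H](C)[C@]34C[C@@]5(C(=O)O[C@H]6CC(C)=C([C@H](C)CCCOC(C)=O)[C@H](O)[C@H]65)[C@H](C(C)=C3C[C@@H]12)[C@@H]4OC(C)=O | target

## Step count and least certain steps

Total step count: 24. Longest linear sequence: 14 steps (steps 1–11, then 22–24). The second branch (steps 12–21) joins at step 22.

Step 22 (key step). Most likely failures: loss of the C2 acetate by β-elimination during enolisation; a 1,5-hydrogen shift of the dienol ether before cycloaddition; addition on the acetate-bearing face of the diene; or closure in the other regiochemical sense if the ten-membered tether is too loose to override the electronic bias of the siloxydiene. Fallback, from 18 and 34, returning at 40: MeTi(Oi-Pr)3 adds methyl to the C4 ketone of 18 without attacking the esters to give the tertiary carbinol F1. Dehydration of F1 with the Burgess reagent at 23 °C in the presence of excess 34 releases the diene A1, which is intercepted in an untethered Diels–Alder reaction to give 40 directly, after separation from its isomers.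

Step 3. The bulky secondary alkyl group on the furan may slow the hydration that starts the Piancatelli rearrangement, and the hot aqueous Lewis acid may cleave the silyl ether or polymerise the furylcarbinol. Fallback, from 5, returning at 7: anodic methoxylation of the furan in methanol gives the 2,5-dimethoxy-2,5-dihydrofuran F2. Mild aqueous acid unmasks the cis-enedione, which undergoes intramolecular aldol closure and the same isomerisation in phosphate buffer to give 7.

Step 9. Poor facial selectivity of the ene closure relative to C10, or competing Lewis-acid complexation of the enone that stalls cyclisation.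

Step 17. Slow epimerisation at C7' (no dynamic resolution), migration of the β,γ-double bond into conjugation under the buffer, or no enzyme in the panel with the needed sense. Fallback, from 27, returning at 34: L-Selectride reduction and PPTS lactonisation give 29 together with its ring-antipodal diastereomer F3. The mixture is carried through steps 18–21, and lipase-catalysed acetylation then removes the unwanted diastereomer as its 6'-acetate F4, leaving 34.

Step 21. Oxidation at C9', C14' or C4' instead of C6', delivery of oxygen on the concave face, or over-oxidation to the enone. Fallback, from 33, returning at 34: allylic oxidation with CrO3·3,5-dimethylpyrazole gives the enone F5. Luche reduction from the convex face gives the 6'-epimeric alcohol F6, Mitsunobu reaction with formic acid inverts C6' to the formate F7, and aqueous NaHCO3 cleaves the formate in the presence of the acetate to give 34.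

## Further compounds

F1 | step 22 | (2S,7S,8R,10R)-2-acetoxy-4-hydroxyguaia-1(5),11(13)-dien-12,8-olide (both C4 epimers) | C=C1C(=O)O[C@@H]2C[C@@H](C)C3=C(C[C@@H]12)C(C)(O)C[C@@H]3OC(C)=O
F2 | step 3 | 1-{5-[(2R)-4-(tert-butyldiphenylsilyloxy)butan-2-yl]-2,5-dimethoxy-2,5-dihydrofuran-2-yl}but-3-en-1-ol (mixture at the ring and carbinol centers) | C=CCC(O)C1(OC)C=CC(OC)([C@H](C)CCO[Si](c2ccccc2)(c2ccccc2)C(C)(C)C)O1
F3 | step 17 | (3aR,7aR)-6-methyl-5-[(2R)-pent-4-en-2-yl]-3a,4,7,7a-tetrahydro-1-benzofuran-2(3H)-one | C1C(=O)O[C@@H]2CC(C)=C([C@H](C)CC=C)C[C@H]12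
F4 | step 17 | (4R)-4-[(3aR,4S,7aR)-4-acetoxy-6-methyl-3-methylidene-2-oxo-3a,4,7,7a-tetrahydro-1-benzofuran-5-yl]pentyl acetate | C=C1C(=O)O[C@@H]2CC(C)=C([C@H](C)CCCOC(C)=O)[C@@H](OC(C)=O)[C@H]12
F5 | step 21 | (4R)-4-[(3aS,7aS)-6-methyl-3-methylidene-2,4-dioxo-3a,4,7,7a-tetrahydro-1-benzofuran-5-yl]pentyl acetate | C=C1C(=O)O[C@H]2CC(C)=C([C@H](C)CCCOC(C)=O)C(=O)[C@@H]12
F6 | step 21 | (4R)-4-[(3aR,4S,7aS)-4-hydroxy-6-methyl-3-methylidene-2-oxo-3a,4,7,7a-tetrahydro-1-benzofuran-5-yl]pentyl acetate | C=C1C(=O)O[C@H]2CC(C)=C([C@H](C)CCCOC(C)=O)[C@@H](O)[C@@H]12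
F7 | step 21 | (4R)-4-[(3aS,4R,7aS)-4-formyloxy-6-methyl-3-methylidene-2-oxo-3a,4,7,7a-tetrahydro-1-benzofuran-5-yl]pentyl acetate | C=C1C(=O)O[C@H]2CC(C)=C([C@H](C)CCCOC(C)=O)[C@H](OC=O)[C@@H]12
A1 | alternative 1 | (2S,7S,8R,10R)-2-acetoxyguaia-1(5),3,11(13)-trien-12,8-olide | C=C1C(=O)O[C@@H]2C[C@@H](C)C3=C(C[C@@H]12)C(C)=C[C@@H]3OC(C)=O
A2 | alternative 2 | (7S,8R,10R)-2,2-dimethoxyguaia-1(5),3,11(13)-trien-12,8-olide | C=C1C(=O)O[C@@H]2C[C@@H](C)C3=C(C[C@@H]12)C(C)=CC3(OC)OC
A3 | alternative 2 | 2-oxo analogue of 40 lacking the C2 acetate (7-norbornenone adduct) | C=C1C(=O)O[C@@H]2C[C@@H](C)[C@]34C[C@@]5(C(=O)O[C@H]6CC(C)=C([C@H](C)CCCOC(C)=O)[C@H](O)[C@H]65)[C@H](C(C)=C3C[C@@H]12)C4=O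
A4 | alternative 3 | (7S,8R,10R)-2-oxo-2,3-secoguaia-1(5),3,11(13)-trien-12,8-olide | C=C1C(=O)O[C@@H]2C[C@@H](C)C(C=O)=C(C[C@@H]12)C(C)=C
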